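**Plan**

Numbering: ring C1 (side chain), C2 (OH), C3 (angelate), C4 (Me) and C5 (epoxide), C6 (CH2); chain C7(=C14H2), C8 (angelate), C9, C10–C11 (epoxide). The enabling feature is that C1, flanked by the cis oxygens on C2 and C3, is joined through C6 to the C4(Me)=C5 alkene hidden in the ring epoxide, so that C1=C7–O–C4–C5=C6 is a [3,3] array inside a six-membered lactone.
Cuts, in retrosynthetic order: both angelate C–O bonds and the two epoxide oxygens; C7–C8 (alkenyl triflate plus aldehyde); C7–C14 (MeLi on a lactone); C1–C6 (sigmatropic, opening the carbocycle to lactone 12); C4–CH3 and C4–C5 (two Grignard additions).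
Forward: 2-deoxy-L-ribose → acetonide δ-lactone 12 → cyclohexene acid 15 (the only carbocycle, step 8) → bridged γ-lactone 17, which tells O3 from O2 → methyl ketone, ring epoxide, C3 angelate → side chain at C7 → C8 angelate → C10–C11 epoxide.
Stereochemistry: C2 and C3 come from the sugar; C4 from chelate-controlled MeMgBr addition; C1 by transfer from C4 in the rearrangement; the ring epoxide from O3–H-directed VO(acac)2 epoxidation; C8 from a Corey–Bakshi–Shibata reduction; C10 from a Shi epoxidation.

Key step: step 8

Remark: the target numbering above is used for all intermediates. The D-fructose-derived Shi ketone is assumed to give 10R, by analogy with the (R,R)-epoxides it gives from trans-alkenes.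

**Route**

Step 1
Reactants: 1 2-deoxy-L-ribose; 2 2-methoxypropene
Product: 3 2-deoxy-3,4-O-isopropylidene-L-erythro-pentopyranose (anomers)
Conditions: 2-methoxypropene, PPTS (cat.), EtOAc, 0 °C → rt
Reagents that add atoms: 2-methoxypropene, COC(C)=C
Why: Acid-catalysed acetalisation with the enol ether should capture the cis-diol of the pyranose form (the future O2/O3) as a dioxolane and leave the hemiacetal free, without touching a stereocentre.

Step 2
Reactants: 3 lactol acetonide
Product: 4 2-deoxy-3,4-O-isopropylidene-L-erythro-pentono-1,5-lactone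
Conditions: TEMPO (cat.), PhI(OAc)2, CH2Cl2, rt
Reagents that add atoms: none
Why: Oxoammonium (TEMPO) oxidation of a lactol to the lactone is neutral enough to keep the acetonide and brings C7 to the acid level.

Step 3
Reactants: 4 δ-lactone
Product: 5 methyl 2-[(4R,5S)-5-(hydroxymethyl)-2,2-dimethyl-1,3-dioxolan-4-yl]acetate
Conditions: K2CO3 (cat.), MeOH, 0 °C; AcOH to neutral before concentration
Reagents that add atoms: methanol, CO
Why: Base-catalysed transesterification (methanolysis) of the δ-lactone should free the primary alcohol at C4, and neutralising before evaporation prevents re-lactonisation.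

Step 4
Reactants: 5 hydroxy ester
Product: 6 methyl 2-[(4R,5R)-5-formyl-2,2-dimethyl-1,3-dioxolan-4-yl]acetate
Conditions: Dess–Martin periodinane, NaHCO3, CH2Cl2, 0 °C
Reagents that add atoms: none
Why: Buffered Dess–Martin oxidation gives the α-alkoxy aldehyde without epimerising the cis-dioxolane carbon C3.

Step 5
Reactants: 6 aldehyde; 7 vinylmagnesium bromide
Product: 8 methyl 2-[cis-5-(1-hydroxyprop-2-enyl)-2,2-dimethyl-1,3-dioxolan-4-yl]acetate (carbinol epimers)
Conditions: CH2=CHMgBr, THF, −78 °C; aq. NH4Cl at −78 °C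
Reagents that add atoms: vinylmagnesium bromide, C=C[Mg]Br
Why: Grignard 1,2-addition to the aldehyde at −78 °C is far faster than attack on the methyl ester, and the new carbinol centre is erased in the next step, so its configuration does not matter.

Step 6
Reactants: 8 allylic alcohol
Product: 9 methyl 2-[(4R,5R)-2,2-dimethyl-5-(prop-2-enoyl)-1,3-dioxolan-4-yl]acetate
Conditions: Dess–Martin periodinane, NaHCO3, CH2Cl2, 0 °C; used at once
Reagents that add atoms: none
Why: Dess–Martin oxidation of the crude allylic alcohol should give the vinyl ketone under neutral conditions that neither epimerise C3 nor let the δ-hydroxy ester lactonise.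

Step 7
Reactants: 9 vinyl ketone; 10 methylmagnesium bromide
Product: 12 (4R,5R,6S)-6-ethenyl-4,5-(isopropylidenedioxy)-6-methyltetrahydropyran-2-one, via bromomagnesium alkoxide 11 (not isolated)
Conditions: MeMgBr, CH2Cl2/Et2O, −78 °C → rt; aq. NH4Cl
Reagents that add atoms: methylmagnesium bromide, C[Mg]Br
Why: In a Cram-chelate Grignard addition magnesium bridges the ketone oxygen and the dioxolane oxygen on C3, methyl attacks the face opposite the C2 branch and sets C4 with the vinyl group anti to O3, and the tertiary alkoxide then acylates on the methyl ester to close the δ-lactone.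

Step 8
Reactants: 12 vinyl lactone
Product: 15 (3aR,4R,7aS)-2,2,7-trimethyl-3a,4,5,7a-tetrahydro-1,3-benzodioxole-4-carboxylic acid, via silyl ketene acetal 13 (not isolated), via trimethylsilyl ester 14 (not isolated)
Conditions: LDA, Me3SiCl/Et3N (premixed), THF, −78 °C → rt; PhMe, 105 °C; then MeOH/H2O
Reagents that add atoms: none
Why: In situ O-silylation of the lactone enolate gives cyclic ketene acetal 13, whose C1=C7–O–C4–C5=C6 array undergoes a concerted [3,3] shift (Ireland–Claisen rearrangement of a lactone silyl ketene acetal, the known ring-contraction route from alkenyl lactones to cycloalkene carboxylic acids), forming C1–C6 as C4–O breaks and leaving C4=C5 and the C7 silyl ester. The cyclohexene closes by this sigmatropic bond formation across the lactone through a boat, bicyclo[2.2.2]octane-like transition state whose three two-atom bridges are C7–O, C2–C3 and C5=C6; it is a pericyclic ring contraction, not an ionic exo or endo closure. The new stereocentre C1 is controlled by C4: the vinyl group can reach C1 only on its own face of the lactone, the face anti to the acetonide oxygens, so the carboxyl is left cis to O2 and O3. The step needs O-silylation to outrun β-elimination of the C2 oxygen, which Me3SiCl present at −78 °C should secure, and it needs an eclipsed C2–C3 bond in the boat, which the cis-fused dioxolane already imposes.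

Step 9
Reactants: 15 acetonide acid
Product: 17 (1R,5S,8R)-8-hydroxy-4-methyl-6-oxabicyclo[3.2.1]oct-3-en-7-one, via dihydroxy acid 16 (not isolated)
Conditions: Dowex 50W (H+), MeCN/H2O, 40 °C; filter, evaporate; then EDC·HCl, DMAP (cat.), CH2Cl2 (high dilution), rt
Reagents that add atoms: none
Why: Acetal hydrolysis followed by carbodiimide lactonisation should give only the γ-lactone through O3, which is cis-1,3 to the carboxyl, because O2 could close only a β-lactone; this distinguishes O3 (acylated) from O2 (free) and locks C1.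

Step 10
Reactants: 17 hydroxy lactone
Product: 18 (1R,5S,8R)-4-methyl-8-(triethylsilyloxy)-6-oxabicyclo[3.2.1]oct-3-en-7-one
Conditions: Et3SiCl, imidazole, DMF, 0 °C → rt
Reagents that add atoms: chlorotriethylsilane, CC[Si](Cl)(CC)CC
Why: Silylation of the only free hydroxyl protects O2 as a triethylsilyl ether that can be removed at the end under near-neutral fluoride conditions.

Step 11
Reactants: 18 silylated lactone; 19 methyllithium
Product: 21 1-[(1R,5S,6R)-5-hydroxy-4-methyl-6-(triethylsilyloxy)cyclohex-3-en-1-yl]ethanone, via lithium hemiketalate 20 (not isolated)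
Conditions: MeLi (1.05 equiv), THF, −78 °C; AcOH at −78 °C, then rt
Reagents that add atoms: methyllithium, [Li]C
Why: Organolithium addition to a lactone stops at the tetrahedral lithium hemiketalate at −78 °C, which on protonation opens to the C7 methyl ketone (C14 installed) and free O3–H, while the bridgehead position of C1 rules out enolisation.

Step 12
Reactants: 21 hydroxy ketone
Product: 22 4,5-cis-epoxide of 21 (epoxide oxygen, O3–H, O2–Si and acetyl on one ring face)
Conditions: VO(acac)2 (5 mol %), t-BuOOH (decane), CH2Cl2, 0 °C → rt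
Reagents that add atoms: tert-butyl hydroperoxide, CC(C)(C)OO
Why: In this hydroxyl-directed vanadium-catalysed epoxidation the vanadate ester of the allylic O3–H delivers oxygen to the syn face of C4=C5, the only alkene present, which sets C4 and C5 cis to O3.

Step 13
Reactants: 22 epoxy alcohol; 23 angelic acid
Product: 24 C3 angelate of 22
Conditions: angelic acid, 2,4,6-Cl3C6H2COCl, Et3N, PhMe, rt; then 22, 70 °C
Reagents that add atoms: angelic acid, C/C=C(/C)C(=O)O
Why: Yamaguchi esterification through the mixed anhydride, run without DMAP, is the established way to acylate a hindered secondary alcohol with angelic acid while keeping the Z double bond.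

Step 14
Reactants: 24 methyl ketone
Product: 26 C7 enol triflate (1-substituted ethenyl trifluoromethanesulfonate), via potassium enolate 25 (not isolated)
Conditions: KHMDS, THF, −78 °C; then PhNTf2, −78 → −20 °C
Reagents that add atoms: N-phenylbis(trifluoromethanesulfonimide), O=S(=O)(N(c1ccccc1)S(=O)(=O)C(F)(F)F)C(F)(F)F
Why: Kinetic deprotonation at the methyl group followed by O-triflation of the enolate should give the terminal alkenyl triflate without touching the C1 methine or the ester.

Step 15
Reactants: 27 4-methylpent-3-en-1-ol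
Product: 28 4-methylpent-3-enal
Conditions: Dess–Martin periodinane, NaHCO3, CH2Cl2, 0 °C; used as a solution
Reagents that add atoms: none
Why: Buffered Dess–Martin oxidation gives the β,γ-unsaturated aldehyde without moving the double bond into conjugation.

Step 16
Reactants: 26 enol triflate; 28 4-methylpent-3-enal
Product: 30 C8 carbinol (C7=C14H2 with CH(OH)CH2CH=CMe2 on C7; C8 epimers), via alkenylchromium dichloride 29 (not isolated)
Conditions: CrCl2 (4 equiv), NiCl2 (2 mol %), degassed DMF, rt
Reagents that add atoms: 4-methylpent-3-enal, CC(C)=CCC=O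
Why: In the Nozaki–Hiyama–Kishi coupling nickel inserts into the alkenyl triflate and hands the alkenyl group to chromium (trivalent in 29), which adds to the aldehyde under non-basic conditions expected to spare ester, epoxide and silyl ether; C8 is corrected in the next two steps.

Step 17
Reactants: 30 allylic alcohol
Product: 31 α-methylene ketone (C8 ketone)
Conditions: Dess–Martin periodinane, NaHCO3, CH2Cl2, 0 °C
Reagents that add atoms: none
Why: Dess–Martin oxidation converges both C8 epimers on one enone under neutral conditions that should leave the β,γ-alkene in place.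

Step 18
Reactants: 31 enone
Product: 32 (8S)-allylic alcohol
Conditions: (R)-Me-CBS oxazaborolidine (0.5 equiv), catecholborane, PhMe, −78 °C
Reagents that add atoms: none
Why: In the Corey–Bakshi–Shibata reduction the (R)-catalyst treats the branched alkenyl group as the large substituent and delivers hydride to give 8S, and catecholborane at −78 °C avoids hydroboration and conjugate reduction.

Step 19
Reactants: 32 alcohol; 23 angelic acid
Product: 33 3,8-bis-angelate
Conditions: angelic acid, 2,4,6-Cl3C6H2COCl, Et3N, PhMe, rt; then 32, 70 °C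
Reagents that add atoms: angelic acid, C/C=C(/C)C(=O)O
Why: A second Yamaguchi esterification acylates the allylic O8–H with retention at C8 and without Z to E isomerisation.

Step 20
Reactants: 33 bis-angelate
Product: 34 O2-triethylsilyl ether of the target
Conditions: D-fructose-derived Shi ketone (0.3 equiv), Oxone (KHSO5), K2CO3, Bu4NHSO4, MeCN/(MeO)2CH2/aq. Na2B4O7–EDTA, 0 °C
Reagents that add atoms: potassium peroxymonosulfate, [K+].[O-]S(=O)(=O)OO
Why: In the Shi epoxidation the chiral dioxirane attacks the electron-rich trisubstituted C10=C11 through a spiro transition state to give 10R, while the ester-flanked C7=C14 and the enoate double bonds are much slower and the silyl group on O2 blocks acyl migration at the basic pH.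

Step 21
Reactants: 34 silyl ether
Product: 35 target CNP0296086.3
Conditions: Bu4NF/AcOH (1:1), THF, 0 °C → rt
Reagents that add atoms: none
Why: Buffered fluoride desilylation frees O2–H in a near-neutral medium that should prevent both angelate migration from O3 and epoxide opening.

**Compound list**

1 | 2-deoxy-L-ribose | O=CC[C@@H](O)[C@@H](O)CO | starting material
2 | 2-methoxypropene | COC(C)=C | starting material
3 | 2-deoxy-3,4-O-isopropylidene-L-erythro-pentopyranose (anomers) | OC1C[C@H]2OC(C)(C)O[C@H]2CO1 | intermediate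
4 | 2-deoxy-3,4-O-isopropylidene-L-erythro-pentono-1,5-lactone | O=C1C[C@H]2OC(C)(C)O[C@H]2CO1 | intermediate
5 | methyl 2-[(4R,5S)-5-(hydroxymethyl)-2,2-dimethyl-1,3-dioxolan-4-yl]acetate | COC(=O)C[C@H]1OC(C)(C)O[C@H]1CO | intermediate
6 | methyl 2-[(4R,5R)-5-formyl-2,2-dimethyl-1,3-dioxolan-4-yl]acetate | COC(=O)C[C@H]1OC(C)(C)O[C@H]1C=O | intermediate
7 | vinylmagnesium bromide | C=C[Mg]Br | starting material
8 | methyl 2-[cis-5-(1-hydroxyprop-2-enyl)-2,2-dimethyl-1,3-dioxolan-4-yl]acetate (carbinol epimers, ring carbons as in 5) | COC(=O)C[C@H]1OC(C)(C)O[C@H]1C(O)C=C | intermediate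
9 | methyl 2-[(4R,5R)-2,2-dimethyl-5-(prop-2-enoyl)-1,3-dioxolan-4-yl]acetate | COC(=O)C[C@H]1OC(C)(C)O[C@H]1C(=O)C=C | intermediate
10 | methylmagnesium bromide | C[Mg]Br | starting material
11 | bromomagnesium alkoxide of the C4 tertiary carbinol (vinyl anti to O3) | COC(=O)C[C@H]1OC(C)(C)O[C@H]1[C@](C)(C=C)O[Mg]Br | intermediate
12 | (4R,5R,6S)-6-ethenyl-4,5-(isopropylidenedioxy)-6-methyltetrahydropyran-2-one (vinyl anti to the acetonide oxygens) | O=C1C[C@H]2OC(C)(C)O[C@H]2[C@](C)(C=C)O1 | intermediate
13 | trimethylsilyl ketene acetal of 12 (C1=C7) | C[Si](C)(C)OC1=C[C@H]2OC(C)(C)O[C@H]2[C@](C)(C=C)O1 | intermediate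
14 | trimethylsilyl ester of 15 | C[Si](C)(C)OC(=O)[C@@H]1CC=C(C)[C@@H]2OC(C)(C)O[C@H]12 | intermediate
15 | (3aR,4R,7aS)-2,2,7-trimethyl-3a,4,5,7a-tetrahydro-1,3-benzodioxole-4-carboxylic acid (carboxyl cis to both oxygens) | OC(=O)[C@@H]1CC=C(C)[C@@H]2OC(C)(C)O[C@H]12 | intermediate
16 | (1R,5S,6R)-5,6-dihydroxy-4-methylcyclohex-3-ene-1-carboxylic acid (all-cis) | OC(=O)[C@@H]1CC=C(C)[C@H](O)[C@@H]1O | intermediate
17 | (1R,5S,8R)-8-hydroxy-4-methyl-6-oxabicyclo[3.2.1]oct-3-en-7-one | O=C1O[C@H]2C(C)=CC[C@@H]1[C@H]2O | intermediate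
18 | (1R,5S,8R)-4-methyl-8-(triethylsilyloxy)-6-oxabicyclo[3.2.1]oct-3-en-7-one | O=C1O[C@H]2C(C)=CC[C@@H]1[C@H]2O[Si](CC)(CC)CC | intermediate
19 | methyllithium | [Li]C | starting material
20 | lithium hemiketalate from 18 and MeLi | CC1([O-])O[C@H]2C(C)=CC[C@@H]1[C@H]2O[Si](CC)(CC)CC.[Li+] | intermediate
21 | 1-[(1R,5S,6R)-5-hydroxy-4-methyl-6-(triethylsilyloxy)cyclohex-3-en-1-yl]ethanone | CC(=O)[C@@H]1CC=C(C)[C@H](O)[C@@H]1O[Si](CC)(CC)CC | intermediate
22 | 4,5-cis-epoxide of 21 (epoxide O, O3–H, O2–Si and acetyl on one face, C4 methyl on the other) | CC(=O)[C@@H]1C[C@@H]2O[C@]2(C)[C@H](O)[C@@H]1O[Si](CC)(CC)CC | intermediate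
23 | angelic acid, (Z)-2-methylbut-2-enoic acid | C/C=C(/C)C(=O)O | starting material
24 | C3 angelate of 22 | CC(=O)[C@@H]1C[C@@H]2O[C@]2(C)[C@H](OC(=O)/C(C)=C\C)[C@@H]1O[Si](CC)(CC)CC | intermediate
25 | potassium enolate of 24 (C7=C14) | C=C([O-])[C@@H]1C[C@@H]2O[C@]2(C)[C@H](OC(=O)/C(C)=C\C)[C@@H]1O[Si](CC)(CC)CC.[K+] | intermediate
26 | C7 enol triflate of 24 | C=C(OS(=O)(=O)C(F)(F)F)[C@@H]1C[C@@H]2O[C@]2(C)[C@H](OC(=O)/C(C)=C\C)[C@@H]1O[Si](CC)(CC)CC | intermediate
27 | 4-methylpent-3-en-1-ol | CC(C)=CCCO | starting material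
28 | 4-methylpent-3-enal | CC(C)=CCC=O | intermediate
29 | alkenylchromium dichloride from 26 (trivalent chromium on C7) | C=C([Cr](Cl)Cl)[C@@H]1C[C@@H]2O[C@]2(C)[C@H](OC(=O)/C(C)=C\C)[C@@H]1O[Si](CC)(CC)CC | intermediate
30 | C8 carbinol (C8 epimers): ring as in 24, C7(=CH2)–CH(OH)–CH2–CH=CMe2 | C=C(C(O)CC=C(C)C)[C@@H]1C[C@@H]2O[C@]2(C)[C@H](OC(=O)/C(C)=C\C)[C@@H]1O[Si](CC)(CC)CC | intermediate
31 | C8 ketone (α-methylene ketone) | C=C(C(=O)CC=C(C)C)[C@@H]1C[C@@H]2O[C@]2(C)[C@H](OC(=O)/C(C)=C\C)[C@@H]1O[Si](CC)(CC)CC | intermediate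
32 | (8S)-allylic alcohol | C=C([C@H](CC=C(C)C)O)[C@@H]1C[C@@H]2O[C@]2(C)[C@H](OC(=O)/C(C)=C\C)[C@@H]1O[Si](CC)(CC)CC | intermediate
33 | 3,8-bis-angelate, O2 triethylsilyl ether, C10=C11 alkene | C=C([C@H](CC=C(C)C)OC(=O)/C(C)=C\C)[C@@H]1C[C@@H]2O[C@]2(C)[C@H](OC(=O)/C(C)=C\C)[C@@H]1O[Si](CC)(CC)CC | intermediate
34 | O2-triethylsilyl ether of the target (10R epoxide) | C=C([C@H](C[C@H]1OC1(C)C)OC(=O)/C(C)=C\C)[C@@H]1C[C@@H]2O[C@]2(C)[C@H](OC(=O)/C(C)=C\C)[C@@H]1O[Si](CC)(CC)CC | intermediate
35 | CNP0296086.3, (1S,2R,3R,4S,5S,8S,10R) in the numbering above: 3,8-bis(angeloyloxy)-4,5:10,11-diepoxybisabol-7(14)-en-2-ol | C=C([C@H](C[C@H]1OC1(C)C)OC(=O)/C(C)=C\C)[C@@H]1C[C@@H]2O[C@]2(C)[C@H](OC(=O)/C(C)=C\C)[C@@H]1O | target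

**Count**

Total steps: 21. Longest linear sequence: 20 (steps 1–14 and 16–21, from 2-deoxy-L-ribose); step 15 is the one-step side branch.

**Steps most likely to fail**

Step 8. The lactone enolate may lose the C2 oxygen by β-elimination before it is silylated, or the fused ketene acetal may decompose before it reaches the boat geometry at the temperature the shift needs. The fallback makes C1–C6 by alkylation and the ring by metathesis, and lets lactonisation sort out C1. It sets out from aldehyde 6 and returns at 17. MeMgBr (THF, −78 °C) would give the secondary carbinol F1, and Dess–Martin oxidation the methyl ketone F2. Ph3P=CH2 (THF, −78 → 0 °C) would give the isopropenyl ester F3, and LDA then allyl bromide (THF, −78 °C) the α-allyl ester F4 as a mixture at C1. Ring-closing metathesis with second-generation Grubbs catalyst (CH2Cl2, 40 °C) would close the cyclohexene ester F5. Dowex (H+) in aqueous MeCN would give the diol ester F6. DBU in toluene at 80 °C should then equilibrate C1, and since only the epimer with the ester cis to O3 can lactonise, the material is expected to drain into 17.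

Step 7. Conjugate addition to the vinyl ketone, or its enolisation, may compete with 1,2-addition, and facial selectivity is lost if chelation is incomplete. The fallback uses an alkynyl ketone, which does not polymerise and keeps the chelate open to methyl attack. It sets out from aldehyde 6 and returns at 12. (Trimethylsilyl)ethynylmagnesium bromide (THF, −78 °C) would give the propargylic alcohol F7, and Dess–Martin oxidation the ynone F8. MeMgBr (CH2Cl2/Et2O, −78 °C → rt) would add under the same chelate control and lactonise to the silylethynyl lactone F9. Bu4NF/AcOH would give the ethynyl lactone F10. Semihydrogenation (H2, Pd/CaCO3 poisoned with Pb(OAc)2, quinoline, EtOAc) would give 12.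

Step 16. The β,γ-unsaturated aldehyde may isomerise or self-condense, or the chromium salts may open the epoxide, faster than the alkenylchromium adds. The fallback is an acyl Stille coupling that reaches the enone directly. It sets out from triflate 26 and returns at 31, so that step 17 is not needed. Me3SnSnMe3, Pd(PPh3)4 and LiCl (THF, 60 °C) would give the alkenylstannane F11. Commercial 4-methylpent-3-enoic acid and (COCl)2 would give 4-methylpent-3-enoyl chloride F12. The two would be coupled with Pd2(dba)3 and tri(2-furyl)phosphine (zerovalent palladium, THF, rt) to give 31.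

**Further compounds**

F1 | step 8 | methyl 2-[cis-5-(1-hydroxyethyl)-2,2-dimethyl-1,3-dioxolan-4-yl]acetate (carbinol epimers) | COC(=O)C[C@H]1OC(C)(C)O[C@H]1C(C)O
F2 | step 8 | methyl 2-[(4R,5R)-5-acetyl-2,2-dimethyl-1,3-dioxolan-4-yl]acetate | COC(=O)C[C@H]1OC(C)(C)O[C@H]1C(C)=O
F3 | step 8 | methyl 2-[cis-2,2-dimethyl-5-(prop-1-en-2-yl)-1,3-dioxolan-4-yl]acetate | COC(=O)C[C@H]1OC(C)(C)O[C@H]1C(C)=C
F4 | step 8 | methyl 2-[cis-2,2-dimethyl-5-(prop-1-en-2-yl)-1,3-dioxolan-4-yl]pent-4-enoate (C1 epimers) | COC(=O)C(CC=C)[C@H]1OC(C)(C)O[C@H]1C(C)=C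
F5 | step 8 | methyl ester of 15 (C1 epimers) | COC(=O)C1CC=C(C)[C@@H]2OC(C)(C)O[C@H]12
F6 | step 8 | methyl 5,6-dihydroxy-4-methylcyclohex-3-ene-1-carboxylate (cis-diol as in 16, C1 epimers) | COC(=O)C1CC=C(C)[C@H](O)[C@@H]1O
F7 | step 7 | methyl 2-[cis-5-(1-hydroxy-3-trimethylsilylprop-2-ynyl)-2,2-dimethyl-1,3-dioxolan-4-yl]acetate (carbinol epimers) | COC(=O)C[C@H]1OC(C)(C)O[C@H]1C(O)C#C[Si](C)(C)C
F8 | step 7 | methyl 2-[cis-2,2-dimethyl-5-(3-trimethylsilylprop-2-ynoyl)-1,3-dioxolan-4-yl]acetate | COC(=O)C[C@H]1OC(C)(C)O[C@H]1C(=O)C#C[Si](C)(C)C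
F9 | step 7 | 6-(trimethylsilylethynyl) analogue of 12 (alkynyl anti to the acetonide oxygens) | O=C1C[C@H]2OC(C)(C)O[C@H]2[C@](C)(C#C[Si](C)(C)C)O1
F10 | step 7 | 6-ethynyl analogue of 12 | O=C1C[C@H]2OC(C)(C)O[C@H]2[C@](C)(C#C)O1
F11 | step 16 | C7 trimethylstannyl alkene from 26 | C=C([Sn](C)(C)C)[C@@H]1C[C@@H]2O[C@]2(C)[C@H](OC(=O)/C(C)=C\C)[C@@H]1O[Si](CC)(CC)CC
F12 | step 16 | 4-methylpent-3-enoyl chloride | CC(C)=CCC(=O)Cl
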